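**Plan**

- Retrosynthesis: the O4'–prenyl bond and the two O–Si bonds are cut first. Ring C is then opened at C4–C4a (intramolecular Friedel–Crafts acylation), followed by O1–C2 (phenoxide on an enol tosylate), C2–C3 (formylation) and C3–C1' (α-arylation of tert-butyl acetate).
- Forward: ring B is built as a 4-benzyloxy-2,5-dimethoxyphenylacetate, C2 comes from ethyl formate, and ring A is attached through O1 as its bis-TIPS ether. Ring C closes last; benzyl is then exchanged for prenyl and the silyl groups are removed.
- Enabling feature: ring A is a 1,3,5-trioxygenated benzene with a mirror plane through O1–C8a. The two carbons flanking C8a (future C4a and C8) are therefore identical, each ortho to one silyloxy group and para to the other, so acylation at C4a can give only one product.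
- Stereochemistry: the target has no stereocentre. The only stereo element on the way is the enol ether geometry of the acyclic acid, set Z by chelation-controlled tosylation and retentive substitution.

Key step: step 10

Remark: the enol ether of 19 and 20 is drawn Z (aryloxy cis to the carboxyl group); any E isomer formed alongside would be carried on, since the two are expected to interconvert under the acid of step 10.

**Route**

Step 1
Reactants: 1 2,5-dimethoxybenzaldehyde; 2 3-chloroperoxybenzoic acid (mCPBA)
Product: 4 2,5-dimethoxyphenol, via 2,5-dimethoxyphenyl formate 3 (not isolated)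
Conditions: mCPBA, CH2Cl2, 0 °C to rt; NaHCO3 wash; then K2CO3 (cat.), MeOH, rt
Reagents that add atoms: mCPBA, OOC(=O)c1cccc(Cl)c1
Why: Baeyer–Villiger oxidation of an electron-rich benzaldehyde, in which the aryl group migrates in the Criegee intermediate in preference to hydride, followed by base-catalysed methanolysis of the aryl formate 3 to the phenol.

Step 2
Reactants: 4 2,5-dimethoxyphenol; 5 benzyl bromide
Product: 6 1-benzyloxy-2,5-dimethoxybenzene
Conditions: BnBr, K2CO3, acetone, reflux
Reagents that add atoms: benzyl bromide, BrCc1ccccc1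
Why: Williamson ether synthesis, the phenoxide formed with K2CO3 displacing bromide from the benzylic halide by SN2.

Step 3
Reactants: 6 1-benzyloxy-2,5-dimethoxybenzene; 7 N-bromosuccinimide
Product: 8 1-benzyloxy-4-bromo-2,5-dimethoxybenzene
Conditions: NBS, MeCN, 0 °C to rt, dark
Reagents that add atoms: N-bromosuccinimide, O=C1CCC(=O)N1Br
Why: Electrophilic aromatic bromination at the carbon para to the benzyloxy group and ortho to the 5-methoxy group, the most activated unhindered position of this 1,2,4-trioxygenated ring and the same site at which 1,2,4-trimethoxybenzene is substituted.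

Step 4
Reactants: 8 1-benzyloxy-4-bromo-2,5-dimethoxybenzene; 9 tert-butyl acetate
Product: 10 tert-butyl (4-benzyloxy-2,5-dimethoxyphenyl)acetate
Conditions: Pd(dba)2 (cat.), P(t-Bu)3 (cat.), LiN(SiMe3)2, toluene, rt
Reagents that add atoms: tert-butyl acetate, CC(=O)OC(C)(C)C
Why: Palladium-catalysed α-arylation of an ester enolate, in which the zerovalent palladium complex of the bulky electron-rich P(t-Bu)3 inserts into the C–Br bond, the lithium enolate transmetallates and reductive elimination forms the C1'–C3 bond, while the tert-butyl ester resists Claisen self-condensation.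

Step 5
Reactants: 10 tert-butyl (4-benzyloxy-2,5-dimethoxyphenyl)acetate; 11 ethyl formate
Product: 12 tert-butyl (Z)-2-(4-benzyloxy-2,5-dimethoxyphenyl)-3-hydroxyacrylate
Conditions: NaH, HCO2Et, THF, 0 °C to rt; then 1 M HCl
Reagents that add atoms: ethyl formate, CCOC=O
Why: Crossed Claisen condensation with a non-enolisable formate, pulled through by deprotonation of the α-formyl ester, which after acidification should rest as the hydrogen-bonded Z enol.

Step 6
Reactants: 12 tert-butyl (Z)-2-(4-benzyloxy-2,5-dimethoxyphenyl)-3-hydroxyacrylate; 13 4-toluenesulfonyl chloride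
Product: 14 tert-butyl (Z)-2-(4-benzyloxy-2,5-dimethoxyphenyl)-3-(4-toluenesulfonyloxy)acrylate
Conditions: TsCl, TMEDA, LiCl, MeCN, 0 °C
Reagents that add atoms: 4-toluenesulfonyl chloride, Cc1ccc(S(=O)(=O)Cl)cc1
Why: Stereoselective O-sulfonylation of a 1,3-dicarbonyl enol, in which lithium chelation between the enolate oxygen and the ester carbonyl holds the two cis so that the tosylate is expected with Z geometry.

Step 7
Reactants: 15 phloroglucinol; 16 chlorotriisopropylsilane
Product: 17 3,5-bis(triisopropylsilyloxy)phenol
Conditions: TIPSCl (2.0 equiv), imidazole, DMF, 0 °C to rt; chromatography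
Reagents that add atoms: chlorotriisopropylsilane, CC(C)[Si](Cl)(C(C)C)C(C)C
Why: Imidazole-promoted silylation of phenols, which with two equivalents of the bulky chlorosilane should give the bis-silyl ether as the main component of a separable mixture whose mono- and tris-silylated fractions can be recycled.

Step 8
Reactants: 14 tert-butyl (Z)-2-(4-benzyloxy-2,5-dimethoxyphenyl)-3-(4-toluenesulfonyloxy)acrylate; 17 3,5-bis(triisopropylsilyloxy)phenol
Product: 19 tert-butyl (Z)-2-(4-benzyloxy-2,5-dimethoxyphenyl)-3-[3,5-bis(triisopropylsilyloxy)phenoxy]acrylate, via sodium 3,5-bis(triisopropylsilyloxy)phenoxide 18 (not isolated)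
Conditions: NaH, THF, 0 °C; then 14, 0 °C to rt
Reagents that add atoms: none
Why: Nucleophilic vinylic substitution by addition–elimination, the phenoxide adding to the unhindered β-carbon of the acrylate and the ester-stabilised carbanion expelling tosylate before it can rotate, so that retention to the Z enol ether (O1–C2 bond) is expected.

Step 9
Reactants: 19 tert-butyl (Z)-2-(4-benzyloxy-2,5-dimethoxyphenyl)-3-[3,5-bis(triisopropylsilyloxy)phenoxy]acrylate
Product: 20 (Z)-2-(4-benzyloxy-2,5-dimethoxyphenyl)-3-[3,5-bis(triisopropylsilyloxy)phenoxy]acrylic acid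
Conditions: CF3CO2H, CH2Cl2 (1:4), 0 °C; evaporation with toluene
Reagents that add atoms: none
Why: Acidolysis of a tert-butyl ester, in which protonation and loss of the tert-butyl cation as isobutene free the acid under anhydrous conditions that the aryl TIPS ethers, the benzyl ether and the enol ether should tolerate.

Step 10
Reactants: 20 (Z)-2-(4-benzyloxy-2,5-dimethoxyphenyl)-3-[3,5-bis(triisopropylsilyloxy)phenoxy]acrylic acid; 21 trifluoroacetic anhydride
Product: 23 4'-benzyloxy-2',5'-dimethoxy-5,7-bis(triisopropylsilyloxy)isoflavone, via mixed trifluoroacetic anhydride 22 (not isolated)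
Conditions: (CF3CO)2O, CH2Cl2, 0 °C to rt
Reagents that add atoms: none
Why: The anhydride turns the acid into the mixed anhydride 22, whose carbonyl carbon (or the acylium ion it ionises to) is attacked by the ring A carbon next to C8a, and loss of a proton from the arenium ion forms the C4–C4a bond and the pyranone. The closest known reaction type is the acid-mediated cyclisation of 3-aryloxyacrylic and aryloxyfumaric acids to chromones, an intramolecular Friedel–Crafts acylation. Ring C closes in a 6-exo-trig mode, the anhydride C=O being the exocyclic π bond. No stereocentre is formed; the Z enol ether places the acyl group cis to the aryloxy group, and an E isomer should be drawn in because reversible protonation at C3 by the trifluoroacetic acid released lets the two interconvert. Regioselectivity on ring A is the only selectivity needed and is secured by symmetry: the two carbons flanking C8a are equivalent, each is ortho to one silyloxy group and para to the other, and the carbon between the two silyloxy groups is out of reach of the tether. Benzyl on O4' in place of prenyl and the bulky TIPS groups are chosen to survive the acid, and ring B cannot compete because attack there would give a four-membered ring.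

Step 11
Reactants: 23 4'-benzyloxy-2',5'-dimethoxy-5,7-bis(triisopropylsilyloxy)isoflavone
Product: 24 4'-hydroxy-2',5'-dimethoxy-5,7-bis(triisopropylsilyloxy)isoflavone
Conditions: H2 (1 atm), 10% Pd/C, EtOAc, rt
Reagents that add atoms: none
Why: Catalytic hydrogenolysis of a benzyl aryl ether, cleavage of the benzylic C–O bond on palladium being much faster than reduction of the vinylogous ester double bond of the chromone, with the silyl ethers inert.

Step 12
Reactants: 24 4'-hydroxy-2',5'-dimethoxy-5,7-bis(triisopropylsilyloxy)isoflavone; 25 prenol (3-methylbut-2-en-1-ol)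
Product: 26 2',5'-dimethoxy-4'-(3-methylbut-2-enyloxy)-5,7-bis(triisopropylsilyloxy)isoflavone
Conditions: prenol, PPh3, DIAD, THF, 0 °C to rt
Reagents that add atoms: prenol, CC(C)=CCO
Why: Mitsunobu etherification, in which the phenol attacks the alkoxyphosphonium ion of the primary allylic alcohol by SN2 under neutral conditions that leave the aryl silyl ethers in place where a carbonate-mediated alkylation might not.

Step 13
Reactants: 26 2',5'-dimethoxy-4'-(3-methylbut-2-enyloxy)-5,7-bis(triisopropylsilyloxy)isoflavone
Product: 27 brandisianin A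
Conditions: Bu4NF, AcOH, THF, 0 °C
Reagents that add atoms: none
Why: Fluoride-induced desilylation driven by the strength of the Si–F bond, with acetic acid buffering the phenoxides and the allylic ether, the methyl ethers and the chromone left untouched.

**Compound list**

1 | 2,5-dimethoxybenzaldehyde | COc1ccc(OC)c(C=O)c1 | starting material
2 | 3-chloroperoxybenzoic acid (mCPBA) | OOC(=O)c1cccc(Cl)c1 | starting material
3 | 2,5-dimethoxyphenyl formate | COc1ccc(OC)c(OC=O)c1 | intermediate (not isolated)
4 | 2,5-dimethoxyphenol | COc1ccc(OC)c(O)c1 | intermediate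
5 | benzyl bromide | BrCc1ccccc1 | starting material
6 | 1-benzyloxy-2,5-dimethoxybenzene | COc1ccc(OC)c(OCc2ccccc2)c1 | intermediate
7 | N-bromosuccinimide | O=C1CCC(=O)N1Br | starting material
8 | 1-benzyloxy-4-bromo-2,5-dimethoxybenzene | COc1cc(OCc2ccccc2)c(OC)cc1Br | intermediate
9 | tert-butyl acetate | CC(=O)OC(C)(C)C | starting material
10 | tert-butyl (4-benzyloxy-2,5-dimethoxyphenyl)acetate | CC(C)(C)OC(=O)Cc1cc(OC)c(OCc2ccccc2)cc1OC | intermediate
11 | ethyl formate | CCOC=O | starting material
12 | tert-butyl (Z)-2-(4-benzyloxy-2,5-dimethoxyphenyl)-3-hydroxyacrylate (enol of the α-formyl ester, OH cis to the ester) | CC(C)(C)OC(=O)/C(=C\O)c1cc(OC)c(OCc2ccccc2)cc1OC | intermediate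
13 | 4-toluenesulfonyl chloride | Cc1ccc(S(=O)(=O)Cl)cc1 | starting material
14 | tert-butyl (Z)-2-(4-benzyloxy-2,5-dimethoxyphenyl)-3-(4-toluenesulfonyloxy)acrylate | CC(C)(C)OC(=O)/C(=C\OS(=O)(=O)c1ccc(C)cc1)c1cc(OC)c(OCc2ccccc2)cc1OC | intermediate
15 | phloroglucinol | Oc1cc(O)cc(O)c1 | starting material
16 | chlorotriisopropylsilane | CC(C)[Si](Cl)(C(C)C)C(C)C | starting material
17 | 3,5-bis(triisopropylsilyloxy)phenol | CC(C)[Si](Oc1cc(O)cc(O[Si](C(C)C)(C(C)C)C(C)C)c1)(C(C)C)C(C)C | intermediate
18 | sodium 3,5-bis(triisopropylsilyloxy)phenoxide | [Na+].[O-]c1cc(O[Si](C(C)C)(C(C)C)C(C)C)cc(O[Si](C(C)C)(C(C)C)C(C)C)c1 | intermediate (not isolated)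
19 | tert-butyl (Z)-2-(4-benzyloxy-2,5-dimethoxyphenyl)-3-[3,5-bis(triisopropylsilyloxy)phenoxy]acrylate | CC(C)(C)OC(=O)/C(=C\Oc1cc(O[Si](C(C)C)(C(C)C)C(C)C)cc(O[Si](C(C)C)(C(C)C)C(C)C)c1)c1cc(OC)c(OCc2ccccc2)cc1OC | intermediate
20 | (Z)-2-(4-benzyloxy-2,5-dimethoxyphenyl)-3-[3,5-bis(triisopropylsilyloxy)phenoxy]acrylic acid | OC(=O)/C(=C\Oc1cc(O[Si](C(C)C)(C(C)C)C(C)C)cc(O[Si](C(C)C)(C(C)C)C(C)C)c1)c1cc(OC)c(OCc2ccccc2)cc1OC | intermediate
21 | trifluoroacetic anhydride | O=C(OC(=O)C(F)(F)F)C(F)(F)F | starting material
22 | (Z)-2-(4-benzyloxy-2,5-dimethoxyphenyl)-3-[3,5-bis(triisopropylsilyloxy)phenoxy]acrylic trifluoroacetic anhydride | O=C(OC(=O)C(F)(F)F)/C(=C\Oc1cc(O[Si](C(C)C)(C(C)C)C(C)C)cc(O[Si](C(C)C)(C(C)C)C(C)C)c1)c1cc(OC)c(OCc2ccccc2)cc1OC | intermediate (not isolated)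
23 | 4'-benzyloxy-2',5'-dimethoxy-5,7-bis(triisopropylsilyloxy)isoflavone [3-(4-benzyloxy-2,5-dimethoxyphenyl)-5,7-bis(triisopropylsilyloxy)chromen-4-one] | CC(C)[Si](C(C)C)(C(C)C)Oc1cc(O[Si](C(C)C)(C(C)C)C(C)C)c2c(=O)c(-c3cc(OC)c(OCc4ccccc4)cc3OC)coc2c1 | intermediate
24 | 4'-hydroxy-2',5'-dimethoxy-5,7-bis(triisopropylsilyloxy)isoflavone | CC(C)[Si](C(C)C)(C(C)C)Oc1cc(O[Si](C(C)C)(C(C)C)C(C)C)c2c(=O)c(-c3cc(OC)c(O)cc3OC)coc2c1 | intermediate
25 | prenol (3-methylbut-2-en-1-ol) | CC(C)=CCO | starting material
26 | 2',5'-dimethoxy-4'-(3-methylbut-2-enyloxy)-5,7-bis(triisopropylsilyloxy)isoflavone | CC(C)[Si](C(C)C)(C(C)C)Oc1cc(O[Si](C(C)C)(C(C)C)C(C)C)c2c(=O)c(-c3cc(OC)c(OCC=C(C)C)cc3OC)coc2c1 | intermediate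
27 | brandisianin A [5,7-dihydroxy-3-[2,5-dimethoxy-4-(3-methylbut-2-enyloxy)phenyl]chromen-4-one] | COc1cc(-c2coc3cc(O)cc(O)c3c2=O)c(OC)cc1OCC=C(C)C | target

**Step count and risks**

Total steps: 13. Longest linear sequence: 12 steps (1–6, then 8–13); step 7 is a one-step branch.

Step 10 (ring closure). The mixed anhydride may be consumed by intermolecular acylation or by C-trifluoroacetylation of the electron-rich rings. A silyl ether may be lost in the acid, and an E enol ether may isomerise too slowly to feed the closure. Fallback: the same C4–C4a bond is made intermolecularly on unprotected phloroglucinol, which has the same symmetry, and O1–C2 is closed afterwards. Ester 10 is cleaved with CF3CO2H in CH2Cl2 to (4-benzyloxy-2,5-dimethoxyphenyl)acetic acid F1. F1 acylates phloroglucinol 15 in BF3·OEt2 at about 60 °C to give 2-(4-benzyloxy-2,5-dimethoxyphenyl)-1-(2,4,6-trihydroxyphenyl)ethan-1-one F2. Condensation of F2 with Me2NCH(OMe)2 in THF at 60 °C closes the pyranone to 4'-benzyloxy-5,7-dihydroxy-2',5'-dimethoxyisoflavone F3. Silylation of both hydroxyl groups with TIPSOTf and 2,6-lutidine in CH2Cl2 returns to the route at 23.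

Step 8 (enol ether formation). The phenoxide may attack sulfur instead of the β-carbon, transferring the sulfonyl group and releasing the enolate of 12. Silyl groups may migrate between phenoxides, and the carbanion may rotate before tosylate leaves, eroding the geometry. Fallback: the sulfonate is replaced by a vinylogous acid chloride whose only electrophilic site is carbon, and the preformed phenoxide by amine catalysis. Enol 12 is treated with (COCl)2 and catalytic DMF in CH2Cl2 at 0 °C to give tert-butyl (Z)-2-(4-benzyloxy-2,5-dimethoxyphenyl)-3-chloroacrylate F4 (either geometry would serve). F4 and phenol 17 with Et3N and catalytic DABCO in CH2Cl2 should then give the enol ether by amine-catalysed addition–elimination, rejoining the route at 19.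

Step 7 (partial silylation). The three hydroxyl groups silylate almost independently, so over- and under-silylation accompany the wanted bis-ether and throughput suffers. Fallback: exhaustive silylation followed by a single, self-limiting desilylation. Phloroglucinol 15 is converted with excess TIPSCl and imidazole in DMF into 1,3,5-tris(triisopropylsilyloxy)benzene F5. One equivalent of Bu4NF in THF at −78 °C, quenched with AcOH, should remove one silyl group: the phenoxide released by the first cleavage makes the remaining aryloxy groups poorer leaving groups, and fluoride is limiting. This rejoins the route at 17.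

**Further compounds**

F1 | step 10 | (4-benzyloxy-2,5-dimethoxyphenyl)acetic acid | OC(=O)Cc1cc(OC)c(OCc2ccccc2)cc1OC
F2 | step 10 | 2-(4-benzyloxy-2,5-dimethoxyphenyl)-1-(2,4,6-trihydroxyphenyl)ethan-1-one | O=C(Cc1cc(OC)c(OCc2ccccc2)cc1OC)c1c(O)cc(O)cc1O
F3 | step 10 | 4'-benzyloxy-5,7-dihydroxy-2',5'-dimethoxyisoflavone | COc1cc(-c2coc3cc(O)cc(O)c3c2=O)c(OC)cc1OCc1ccccc1
F4 | step 8 | tert-butyl (Z)-2-(4-benzyloxy-2,5-dimethoxyphenyl)-3-chloroacrylate | CC(C)(C)OC(=O)/C(=C\Cl)c1cc(OC)c(OCc2ccccc2)cc1OC
F5 | step 7 | 1,3,5-tris(triisopropylsilyloxy)benzene | CC(C)[Si](Oc1cc(O[Si](C(C)C)(C(C)C)C(C)C)cc(O[Si](C(C)C)(C(C)C)C(C)C)c1)(C(C)C)C(C)C
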